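## Retrosynthetic overview

1. The disubstituted E-alkene is cut by cross-metathesis. This gives a vinyl tetrahydrofuran–lactone (left half) and a 3-(dienyl)butenolide (right half).
2. Key disconnection in the left half: the tetrahydrofuran C–O bond at its CH carbon, together with the lactone acyl C–O bond. Both open to an acyclic (R)-tertiary-carbinol E-alkenoate. Forward, they close by directed epoxidation, 5-exo opening with inversion, then lactonisation.
3. The alkenoate goes back through Johnson–Claisen and Schenck ene steps to (R)-linalool, which supplies the quaternary C–O stereocentre.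
4. Right half: an sp2–sp3 Negishi bond joins 3-bromobutenolide to a homoallylic zinc reagent. That reagent comes from methylalumination of pent-1-en-4-yne and oxirane opening.
5. Ring order: the butenolide is bought as furan-2(5H)-one. The tetrahydrofuran forms next and the γ-lactone last, both in one flask.

Assumption: commercial (R)-(−)-linalool (about 95% ee) is used as bought, and the diamine-derived bishydroxamic acid is chosen to be the ligand antipode that sends oxygen to the alkene face needed in step 3.

## Route

Step 1
Reactants: 1 (R)-(−)-linalool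
Product: 3 (6R)-2,6-dimethylocta-1,7-diene-3,6-diol, via allylic hydroperoxide 2 (not isolated)
Conditions: O2 (1 atm), tetraphenylporphyrin (0.2 mol%), white LED, CH2Cl2, 0 °C; then PPh3 (1.1 equiv), 0 °C → rt
Reagents that add atoms: oxygen (O=O)
Why: Schenck ene reaction: singlet oxygen attacks only the electron-rich trisubstituted alkene (the vinyl group is inert), abstraction of a methyl hydrogen puts the hydroperoxide on C3 next to a new isopropenyl group and PPh3 reduces the O–O bond; C6 is untouched, the new C3 centre forms about 1:1 and is erased in step 2, and the regioisomeric tertiary product (roughly half of the material) is removed by chromatography.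

Step 2
Reactants: 3 (6R)-2,6-dimethylocta-1,7-diene-3,6-diol; 4 triethyl orthoacetate
Product: 6 ethyl (4E,8R)-8-hydroxy-4,8-dimethyldeca-4,9-dienoate, via ketene acetal 5 (not isolated)
Conditions: EtCO2H (5 mol%), neat in 4 (4 equiv), 125 °C, EtOH distilled off, about 2 h, stopped at full conversion of 3
Reagents that add atoms: none
Why: Johnson–Claisen rearrangement: the unhindered secondary allylic hydroxyl exchanges into the orthoester much faster than the tertiary one, and the chair transition state of 5 with the chain equatorial gives the E-trisubstituted alkene (typically >95:5) while the tertiary carbinol centre is not involved.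

Step 3
Reactants: 6 ethyl (4E,8R)-8-hydroxy-4,8-dimethyldeca-4,9-dienoate
Product: 9 (5S)-5-methyl-5-[(2R,5R)-5-methyl-5-vinyltetrahydrofuran-2-yl]dihydrofuran-2(3H)-one, via epoxide 7 (not isolated), via tetrahydrofuran hydroxy ester 8 (not isolated)
Conditions: Hf(OtBu)4 (10 mol%), trans-N,N′-dihydroxy-N,N′-bis(diphenylacetyl)cyclohexane-1,2-diamine (11 mol%, using the enantiomer that gives epoxide 7), DMPU (20 mol%), cumene hydroperoxide (1.5 equiv), 4 Å MS, toluene, 0 °C → 40 °C
Reagents that add atoms: cumene hydroperoxide (CC(C)(OO)c1ccccc1)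
Why: Proposed new method: hydroxyl-directed asymmetric epoxidation of a tertiary bishomoallylic alcohol, run on as a one-flask epoxide-opening and lactonisation cascade; alkoxide exchange puts the tertiary carbinol of 6 and the cumyl peroxide on tetravalent hafnium inside the C2-symmetric bishydroxamate pocket; the short tether lets only the electron-rich C4=C5 alkene reach the bound peroxide oxygen (the monosubstituted vinyl group is far less nucleophilic, as in VO(acac)2/t-BuOOH oxidations of linalool); concerted oxygen transfer turns the E-alkene into trans-epoxide 7 with the face fixed by the ligand (4S,5S); the hafnium-bound alkoxide then attacks C5 from the rear in a 5-exo-tet SN2 opening, so C5 inverts to R and the ring is 2,5-trans because the carbinol carbon is already R, and with no cation there is no 6-endo ether and no ester participation; the tertiary alkoxide freed at C4 keeps its C–O bond (S) and closes onto the ethyl ester, and the expelled ethoxide is exchanged for the next molecule of 6; any material from the minor linalool enantiomer ends up as the separable cis diastereomer; the closest known reaction types are the zirconium- or hafnium-bishydroxamic acid epoxidation of primary homoallylic and bishomoallylic alcohols and of tertiary allylic alcohols, and the VO(acac)2/t-BuOOH epoxidation–cyclisation of bishomoallylic alcohols; new here are the tertiary bishomoallylic director, the double stereodifferentiation and the three C–O bonds made in one operation.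

Step 4
Reactants: 10 pent-1-en-4-yne; 11 oxirane
Product: 14 (3E)-4-methylhepta-3,6-dien-1-ol, via alkenylalane 12 (not isolated), via lithium aluminate 13 (not isolated)
Conditions: AlMe3 (2 equiv), Cp2ZrCl2 (20 mol%), CH2Cl2, 0 °C → rt; volatiles removed, hexane, n-BuLi, 0 °C; 11, THF, 0 °C → rt; aq. HCl
Reagents that add atoms: trimethylaluminium (C[Al](C)C)
Why: Negishi zirconium-catalysed methylalumination: syn addition of Me–Al across the terminal alkyne (methyl to the internal carbon, >98% E, the alkene is untouched), and the derived aluminate opens oxirane with retention of alkene geometry.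

Step 5
Reactants: 14 (3E)-4-methylhepta-3,6-dien-1-ol
Product: 15 (4E)-7-iodo-4-methylhepta-1,4-diene
Conditions: I2, PPh3, imidazole, CH2Cl2, 0 °C
Reagents that add atoms: iodine ([I][I])
Why: Appel-type (Garegg–Samuelsson) iodination: iodide displaces the oxyphosphonium group by SN2 at a primary carbon and the alkenes are not touched.

Step 6
Reactants: 16 furan-2(5H)-one
Product: 18 3-bromofuran-2(5H)-one, via dibromolactone 17 (not isolated)
Conditions: Br2, CH2Cl2, rt → reflux; then Et3N, 0 °C
Reagents that add atoms: bromine (BrBr)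
Why: Bromine adds to the enoate C=C, then E1cB-type dehydrobromination removes the acidic C3–H and expels the C4 bromide, so bromine stays on C3.

Step 7
Reactants: 15 (4E)-7-iodo-4-methylhepta-1,4-diene; 18 3-bromofuran-2(5H)-one
Product: 20 3-[(3E)-4-methylhepta-3,6-dien-1-yl]furan-2(5H)-one, via alkylzinc iodide 19 (not isolated)
Conditions: 15, Zn dust, LiCl, THF, 40 °C; then 18, Pd(OAc)2 (2 mol%), SPhos (4 mol%), THF, rt
Reagents that add atoms: none
Why: Negishi sp3–sp2 cross-coupling: zinc inserts into the primary C–I bond, zerovalent palladium adds quickly into the activated C3–Br bond, the bulky biaryl phosphine favours reductive elimination over β-hydride elimination, and the mild zinc reagent tolerates the lactone and keeps the E-alkene.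

Step 8
Reactants: 9 (5S)-5-methyl-5-[(2R,5R)-5-methyl-5-vinyltetrahydrofuran-2-yl]dihydrofuran-2(3H)-one; 20 3-[(3E)-4-methylhepta-3,6-dien-1-yl]furan-2(5H)-one
Product: 21 3-[(3E,6E)-4-methyl-7-{(2R,5R)-2-methyl-5-[(2S)-2-methyl-5-oxotetrahydrofuran-2-yl]tetrahydrofuran-2-yl}hepta-3,6-dien-1-yl]furan-2(5H)-one (target)
Conditions: second-generation Hoveyda–Grubbs catalyst (2 × 5 mol%), 1,4-benzoquinone (10 mol%), 20 (2 equiv), CH2Cl2, 40 °C, argon sparge
Reagents that add atoms: none
Why: Olefin cross-metathesis between an unhindered terminal alkene (20, dimerises fast and reversibly) and a vinyl group on a fully substituted carbon (9, does not dimerise) is cross-selective; the quaternary neighbour enforces the E-alkene, benzoquinone suppresses migration of the skipped diene, and the trisubstituted and butenolide alkenes and all three stereocentres are spectators.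

## Compound list

1 | (R)-(−)-linalool, (3R)-3,7-dimethylocta-1,6-dien-3-ol | C=C[C@](C)(O)CCC=C(C)C | starting material
2 | (3R)-6-hydroperoxy-3,7-dimethylocta-1,7-dien-3-ol (both C6 epimers) | C=C[C@](C)(O)CCC(OO)C(C)=C | intermediate
3 | (6R)-2,6-dimethylocta-1,7-diene-3,6-diol (both C3 epimers) | C=C[C@](C)(O)CCC(O)C(C)=C | intermediate
4 | triethyl orthoacetate | CC(OCC)(OCC)OCC | starting material
5 | (3R)-6-[(1-ethoxyethenyl)oxy]-3,7-dimethylocta-1,7-dien-3-ol | C=C[C@](C)(O)CCC(OC(=C)OCC)C(C)=C | intermediate
6 | ethyl (4E,8R)-8-hydroxy-4,8-dimethyldeca-4,9-dienoate | CCOC(=O)CC/C(C)=C/CC[C@@](C)(O)C=C | intermediate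
7 | ethyl 3-{(2S,3S)-3-[(3R)-3-hydroxy-3-methylpent-4-en-1-yl]-2-methyloxiran-2-yl}propanoate | CCOC(=O)CC[C@]1(C)O[C@H]1CC[C@@](C)(O)C=C | intermediate
8 | ethyl (4S)-4-hydroxy-4-[(2R,5R)-5-methyl-5-vinyltetrahydrofuran-2-yl]pentanoate | C=C[C@@]1(C)CC[C@H]([C@@](C)(O)CCC(=O)OCC)O1 | intermediate
9 | (5S)-5-methyl-5-[(2R,5R)-5-methyl-5-vinyltetrahydrofuran-2-yl]dihydrofuran-2(3H)-one | C=C[C@@]1(C)CC[C@H]([C@]2(C)CCC(=O)O2)O1 | intermediate
10 | pent-1-en-4-yne | C=CCC#C | starting material
11 | oxirane | C1CO1 | starting material
12 | dimethyl[(1E)-2-methylpenta-1,4-dien-1-yl]alane | C=CC/C(C)=C/[Al](C)C | intermediate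
13 | lithium butyl(dimethyl)[(1E)-2-methylpenta-1,4-dien-1-yl]aluminate | [Li+].C=CC/C(C)=C/[Al-](C)(C)CCCC | intermediate
14 | (3E)-4-methylhepta-3,6-dien-1-ol | C=CC/C(C)=C/CCO | intermediate
15 | (4E)-7-iodo-4-methylhepta-1,4-diene | C=CC/C(C)=C/CCI | intermediate
16 | furan-2(5H)-one | O=C1C=CCO1 | starting material
17 | trans-3,4-dibromodihydrofuran-2(3H)-one (racemic) | O=C1OCC(Br)C1Br | intermediate
18 | 3-bromofuran-2(5H)-one | O=C1OCC=C1Br | intermediate
19 | [(3E)-4-methylhepta-3,6-dien-1-yl]zinc iodide | C=CC/C(C)=C/CC[Zn]I | intermediate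
20 | 3-[(3E)-4-methylhepta-3,6-dien-1-yl]furan-2(5H)-one | C=CC/C(C)=C/CCC1=CCOC1=O | intermediate
21 | 3-[(3E,6E)-4-methyl-7-{(2R,5R)-2-methyl-5-[(2S)-2-methyl-5-oxotetrahydrofuran-2-yl]tetrahydrofuran-2-yl}hepta-3,6-dien-1-yl]furan-2(5H)-one | C/C(=C\CCC1=CCOC1=O)C/C=C/[C@@]1(C)CC[C@H]([C@]2(C)CCC(=O)O2)O1 | target

## Step count and risks

Total step count: 8.

Longest linear sequence: 4 (steps 1, 2, 3, 8). The branch 4, 5, 7, 8 is equally long.

**Step 3 (the proposed new method).** Face selectivity, catalyst turnover with a tertiary carbinol and the cascade itself are all untested. The fallback sets out from 6 and comes back at 9, using known chemistry. Reagent-controlled Shi epoxidation of 6 is run with the L-fructose-derived ketone (the mirror image of the usual D-fructose-derived catalyst, 30 mol%), KHSO5, K2CO3 and Bu4NHSO4 in MeCN–dimethoxymethane–aqueous borate buffer at 0 °C. It gives epoxide 7, which is now isolated. KOtBu (0.2 equiv) in THF at 0 °C then triggers the 5-exo opening to 8 and the lactonisation to 9.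

**Step 2.** The tertiary allylic hydroxyl of 3 may also enter the orthoester, or the diol may cyclodehydrate. The fallback sets out from 3 and comes back at 6. The two hydroxyls are told apart by acylation instead of by exchange rate. Ac2O/pyridine at 0 °C esterifies only the secondary hydroxyl and gives (6R)-6-hydroxy-2,6-dimethylocta-1,7-dien-3-yl acetate F1. LiN(iPr)2 (2.2 equiv) and Me3SiCl in THF at −78 °C give the silyl ketene acetal (6R)-2,6-dimethyl-6-(trimethylsilyloxy)-3-{[1-(trimethylsilyloxy)ethenyl]oxy}octa-1,7-diene F2. On warming to room temperature this undergoes Ireland–Claisen rearrangement to trimethylsilyl (4E,8R)-4,8-dimethyl-8-(trimethylsilyloxy)deca-4,9-dienoate F3. Dilute HCl frees (4E,8R)-8-hydroxy-4,8-dimethyldeca-4,9-dienoic acid F4, and EtI/K2CO3 in DMF returns to 6.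

**Step 8.** The vinyl group of 9 sits on a fully substituted ether carbon and may react too slowly. The fallback sets out from 6 and comes back at 21. The metathesis is moved to the free tertiary allylic alcohol, a clearly better metathesis partner, and the rings are closed afterwards. Epoxide 7 is made and isolated by the Shi epoxidation described above. Its trisubstituted alkene is gone, so ring-closing metathesis to a cyclopentenol cannot occur. Cross-metathesis of 7 with 20 (second-generation Hoveyda–Grubbs catalyst, CH2Cl2, 40 °C) gives ethyl 3-{(2S,3S)-3-[(3R,4E,7E)-3-hydroxy-3,7-dimethyl-10-(2-oxo-2,5-dihydrofuran-3-yl)deca-4,7-dien-1-yl]-2-methyloxiran-2-yl}propanoate F5. Camphorsulfonic acid (10 mol%) in CH2Cl2 at 0 °C is used because the butenolide does not tolerate alkoxide. It opens the epoxide 5-exo to ethyl (4S)-4-hydroxy-4-{(2R,5R)-5-methyl-5-[(1E,4E)-4-methyl-7-(2-oxo-2,5-dihydrofuran-3-yl)hepta-1,4-dien-1-yl]tetrahydrofuran-2-yl}pentanoate F6, which lactonises in the same flask to 21.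

## Further compounds

F0 | step 3 | none | none
F1 | step 2 | (6R)-6-hydroxy-2,6-dimethylocta-1,7-dien-3-yl acetate | C=C[C@](C)(O)CCC(OC(C)=O)C(C)=C
F2 | step 2 | (6R)-2,6-dimethyl-6-(trimethylsilyloxy)-3-{[1-(trimethylsilyloxy)ethenyl]oxy}octa-1,7-diene | C=C[C@](C)(O[Si](C)(C)C)CCC(OC(=C)O[Si](C)(C)C)C(C)=C
F3 | step 2 | trimethylsilyl (4E,8R)-4,8-dimethyl-8-(trimethylsilyloxy)deca-4,9-dienoate | C[Si](C)(C)OC(=O)CC/C(C)=C/CC[C@@](C)(O[Si](C)(C)C)C=C
F4 | step 2 | (4E,8R)-8-hydroxy-4,8-dimethyldeca-4,9-dienoic acid | OC(=O)CC/C(C)=C/CC[C@@](C)(O)C=C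
F5 | step 8 | ethyl 3-{(2S,3S)-3-[(3R,4E,7E)-3-hydroxy-3,7-dimethyl-10-(2-oxo-2,5-dihydrofuran-3-yl)deca-4,7-dien-1-yl]-2-methyloxiran-2-yl}propanoate | CCOC(=O)CC[C@]1(C)O[C@H]1CC[C@@](C)(O)/C=C/C/C(C)=C/CCC1=CCOC1=O
F6 | step 8 | ethyl (4S)-4-hydroxy-4-{(2R,5R)-5-methyl-5-[(1E,4E)-4-methyl-7-(2-oxo-2,5-dihydrofuran-3-yl)hepta-1,4-dien-1-yl]tetrahydrofuran-2-yl}pentanoate | C/C(=C\CCC1=CCOC1=O)C/C=C/[C@@]1(C)CC[C@H]([C@@](C)(O)CCC(=O)OCC)O1
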